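**Retrosynthetic overview**
1. C12 is added last: 23 ⇐ enol triflate 22 (Pd/CO/MeOH) ⇐ C11 methyl ketone 20. The 3β-propanoate comes from Luche reduction of a 4-en-3-one, the 8β-acetate from trans-diaxial HOBr addition to C8=C9 followed by debromination.
2. The 4,8-dien-3-one 14 ⇐ Saegusa–Ito oxidation of the cis-fused 8-en-3-one 12.
3. Feature and key disconnection: in 12 the chain C3(=O)–C2–C1–C10–C9=C8 (ring A carbons C1 to C3 and the ring B olefin, joined at quaternary C10) is a δ,ε-unsaturated ketone, the mark of an oxy-Cope product. Undoing the [3,3] shift (open C1–C10, close C3–C8) gives the 2-vinylbicyclo[2.2.2]oct-5-en-2-ol 9, on which C7 and C10, para across ring B, are already fixed.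
4. 9 ⇐ ketone 7 + CH2=CHMgBr ⇐ Diels–Alder adduct 4 of o-quinol acetate 2 (from 2,4-dimethylphenol 1) with methyl vinyl ketone 3; the racemate is resolved at 8.
5. Ring order: ring B first, as the cyclohexene ring of the bicyclo[2.2.2]octene ([4+2]); ring A second, closed by the [3,3] shift.

Key step: step 7

Remark: bicyclic compounds 4 to 10 carry bicyclo[2.2.2]octane numbers; from 11 on the atoms carry eudesmane numbers (C14 = methyl on C10, C15 = methyl on C4, side chain C11 to C13 on C7).
Remark: 2, 4, 6, 7 and 8 are racemates; their SMILES show the enantiomer that is carried on after the resolution of step 6.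

**Step 1**
Reactants: 1 2,4-dimethylphenol
Product: 2 rac-6-acetoxy-4,6-dimethylcyclohexa-2,4-dien-1-one
Conditions: Pb(OAc)4, AcOH, rt
Reagents that add atoms: Pb(OAc)4 (lead tetraacetate), CC(=O)O[Pb](OC(C)=O)(OC(C)=O)OC(C)=O
Why: Wessely oxidation, in which the aryloxy derivative of tetravalent lead passes acetate to the methyl-bearing ortho carbon and should give the o-quinol acetate as a racemate (its C6 centre is removed in step 4), with the p-quinol acetate as the expected separable by-product.

**Step 2**
Reactants: 2 rac-6-acetoxy-4,6-dimethylcyclohexa-2,4-dien-1-one; 3 methyl vinyl ketone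
Product: 4 rac-7-endo-acetyl-3-acetoxy-3,5-dimethylbicyclo[2.2.2]oct-5-en-2-one (acetyl syn to C5=C6; 3-acetoxy anti to C5=C6)
Conditions: 3 (5 equiv), PhMe, 90 °C, sealed tube
Reagents that add atoms: none
Why: Diels–Alder reaction with the 2,4-cyclohexadienone as diene, in which the acetyl-bearing carbon should bond to the dienone α-carbon (ortho rule) and the acetyl group should sit endo, syn to the new C5=C6 bridge, which fixes C1, C4 and C7 relative to one another; addition is expected on the acetoxy face, and the excess of 3 should outrun dimerisation of 2.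

**Step 3**
Reactants: 4 rac-7-endo-acetyl-3-acetoxy-3,5-dimethylbicyclo[2.2.2]oct-5-en-2-one; 5 ethylene glycol
Product: 6 rac-3-acetoxy-3,5-dimethyl-7-endo-(2-methyl-1,3-dioxolan-2-yl)bicyclo[2.2.2]oct-5-en-2-one
Conditions: 5, PPTS (cat.), PhH, reflux, azeotropic removal of H2O
Reagents that add atoms: none
Why: Acid-catalysed ketalisation, which should take the methyl ketone alone because the ring carbonyl lies between quaternary C3 and a bridgehead and would gain eclipsing strain on becoming tetrahedral.

**Step 4**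
Reactants: 6 rac-3-acetoxy-3,5-dimethyl-7-endo-(2-methyl-1,3-dioxolan-2-yl)bicyclo[2.2.2]oct-5-en-2-one
Product: 7 rac-3,5-dimethyl-7-endo-(2-methyl-1,3-dioxolan-2-yl)bicyclo[2.2.2]oct-5-en-2-one (3-methyl anti to C5=C6)
Conditions: SmI2 (2.5 equiv), THF/MeOH, −78 °C
Reagents that add atoms: none
Why: Reductive cleavage of an α-acyloxy ketone by two one-electron transfers from divalent samarium, after which MeOH should protonate the samarium enolate on the open olefin face and leave the C3 methyl anti to C5=C6 (this centre is erased in step 9, so its configuration is not critical).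

**Step 5**
Reactants: 7 rac-3,5-dimethyl-7-endo-(2-methyl-1,3-dioxolan-2-yl)bicyclo[2.2.2]oct-5-en-2-one
Product: 8 rac-2-ethenyl-3,5-dimethyl-7-endo-(2-methyl-1,3-dioxolan-2-yl)bicyclo[2.2.2]oct-5-en-2-ol (vinyl syn to C5=C6; OH and 3-methyl anti to it)
Conditions: CH2=CHMgBr, THF, −78 → 0 °C; aq. NH4Cl
Reagents that add atoms: vinylmagnesium bromide, C=C[Mg]Br
Why: Grignard 1,2-addition, which should come from the face of the C5=C6 bridge because the other face is shielded by the exo hydrogens of C7 and C8 and by the C3 methyl, so that C2 is set with the vinyl group syn to the olefin as the [3,3] shift requires.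

**Step 6**
Reactants: 8 rac-2-ethenyl-3,5-dimethyl-7-endo-(2-methyl-1,3-dioxolan-2-yl)bicyclo[2.2.2]oct-5-en-2-ol
Product: 9 2-ethenyl-3,5-dimethyl-7-endo-(2-methyl-1,3-dioxolan-2-yl)bicyclo[2.2.2]oct-5-en-2-ol, single enantiomer (the one that maps onto the 7αH/10β-methyl eudesmane series)
Conditions: preparative HPLC, amylose tris(3,5-dimethylphenylcarbamate) on silica, hexane/i-PrOH, rt
Reagents that add atoms: none
Why: Resolution by chromatography on a chiral stationary phase, for which the tertiary hydroxyl offers a hydrogen-bond donor to the carbamate selector; this step fixes the absolute configuration of the bicyclic frame, and the assignment would be secured by anomalous-dispersion X-ray analysis of bromide 15 made from a sample.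

**Step 7**
Reactants: 9 2-ethenyl-3,5-dimethyl-7-endo-(2-methyl-1,3-dioxolan-2-yl)bicyclo[2.2.2]oct-5-en-2-ol
Product: 12 11,11-ethylenedioxy-4βH,5βH-12-noreudesm-8-en-3-one, via potassium alkoxide 10 (not isolated), via potassium enolate 11 (not isolated)
Conditions: KH, 18-crown-6, THF, 0 °C → rt (50 °C if needed); aq. NH4Cl
Reagents that add atoms: none
Why: KH deprotonates the tertiary alcohol to the potassium alkoxide 10, and with the cation held by 18-crown-6 the oxyanion weakens the adjacent C2–C1 bond so that the 1,5-diene CH2=CH–C2–C1–C6=C5 undergoes a concerted [3,3]-sigmatropic shift, joining the vinyl terminus to C5 (eudesmane C1–C10), breaking C2–C1 (eudesmane C3–C8) and giving the Δ2 enolate 11, which is protonated on carbon at work-up. The closest known reaction type is the alkoxide-accelerated oxy-Cope rearrangement of 2-vinylbicyclo[2.2.2]oct-5-en-2-ols to cis-fused octalones. Ring A (C10–C1–C2–C3–C4–C5) closes as a six-membered carbocycle by pericyclic C–C bond formation inside a six-centre boat array, the only geometry the bicycle allows; it is not a polar exo or endo cyclisation. The one new stereocentre, quaternary C10, is set by the bridged frame, because the vinyl terminus can reach C5 only from the side of the carbinol bridge, so that C14 ends cis to H5 and cis to the endo C7 substituent. The step needs the vinyl group syn to the C5=C6 bridge and the C7 group endo, and both are fixed beforehand by the face selectivity of step 5 and the endo addition of step 2; the ketal and the alkene offer the base nothing to attack.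

**Step 8**
Reactants: 12 11,11-ethylenedioxy-4βH,5βH-12-noreudesm-8-en-3-one
Product: 13 11,11-ethylenedioxy-3-trimethylsilyloxy-5βH-12-noreudesma-3,8-diene
Conditions: Me3SiCl, Et3N, DMF, 90 °C
Reagents that add atoms: chlorotrimethylsilane, C[Si](C)(C)Cl
Why: Silyl enol ether formation under equilibrating conditions, where the tetrasubstituted Δ3 isomer should predominate because a cis-fused 3-decalone enolises towards the ring-fusion side and the C4 methyl adds a further alkyl group to that double bond.

**Step 9**
Reactants: 13 11,11-ethylenedioxy-3-trimethylsilyloxy-5βH-12-noreudesma-3,8-diene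
Product: 14 11,11-ethylenedioxy-12-noreudesma-4,8-dien-3-one
Conditions: Pd(OAc)2 (1.05 equiv), MeCN, rt
Reagents that add atoms: none
Why: Saegusa–Ito oxidation, in which the palladium enolate at C4 (free to change face through its O-bound form) loses the C5 hydride to give the conjugated tetrasubstituted enone, removing the C4 and C5 centres and making C4=C5 electron-poor for the next step.

**Step 10**
Reactants: 14 11,11-ethylenedioxy-12-noreudesma-4,8-dien-3-one
Product: 15 9α-bromo-11,11-ethylenedioxy-8β-hydroxy-12-noreudesm-4-en-3-one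
Conditions: NBS, THF/H2O, 0 °C, dark
Reagents that add atoms: N-bromosuccinimide, O=C1CCC(=O)N1Br; water, O
Why: Bromohydrin formation by anti addition, in which Br+ should add to the α face of C8=C9 (anti to the pseudoaxial C14 methyl) and water should open the bromonium ion trans-diaxially (Fürst–Plattner rule) at C8, the carbon that is not neopentyl, which sets 8β-OH and 9α-Br, while the enone olefin is too electron-poor to compete.

**Step 11**
Reactants: 15 9α-bromo-11,11-ethylenedioxy-8β-hydroxy-12-noreudesm-4-en-3-one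
Product: 16 11,11-ethylenedioxy-8β-hydroxy-12-noreudesm-4-en-3-one
Conditions: Bu3SnH, AIBN (cat.), PhH, 80 °C
Reagents that add atoms: none
Why: Radical chain dehalogenation, in which the stannyl radical abstracts bromine from C9 and the secondary radical takes hydrogen from Bu3SnH, leaving C8 untouched; bromine abstraction is far faster than stannyl addition to the enone.

**Step 12**
Reactants: 16 11,11-ethylenedioxy-8β-hydroxy-12-noreudesm-4-en-3-one
Product: 17 8β-acetoxy-11,11-ethylenedioxy-12-noreudesm-4-en-3-one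
Conditions: Ac2O, DMAP, Et3N, CH2Cl2, rt
Reagents that add atoms: acetic anhydride, CC(=O)OC(C)=O
Why: DMAP-catalysed acylation of the axial 8β-alcohol with retention, done while C3 is still a ketone so that the two ester groups of the target cannot be interchanged.

**Step 13**
Reactants: 17 8β-acetoxy-11,11-ethylenedioxy-12-noreudesm-4-en-3-one
Product: 18 8β-acetoxy-11,11-ethylenedioxy-12-noreudesm-4-en-3β-ol
Conditions: NaBH4, CeCl3·7H2O, MeOH, −78 → −20 °C
Reagents that add atoms: none
Why: Luche reduction, a 1,2-selective hydride addition that should come from the α face, anti to the axial C14 methyl, and so set C3 as the pseudoequatorial 3β-alcohol, with acetate and ketal inert.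

**Step 14**
Reactants: 18 8β-acetoxy-11,11-ethylenedioxy-12-noreudesm-4-en-3β-ol
Product: 19 8β-acetoxy-11,11-ethylenedioxy-3β-propanoyloxy-12-noreudesm-4-ene
Conditions: (EtCO)2O, DMAP, Et3N, CH2Cl2, 0 °C → rt
Reagents that add atoms: propanoic anhydride, CCC(=O)OC(=O)CC
Why: DMAP-catalysed acylation of the secondary allylic alcohol, which proceeds at oxygen with retention at C3.

**Step 15**
Reactants: 19 8β-acetoxy-11,11-ethylenedioxy-3β-propanoyloxy-12-noreudesm-4-ene
Product: 20 8β-acetoxy-3β-propanoyloxy-12-noreudesm-4-en-11-one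
Conditions: PPTS, acetone/H2O, 50 °C
Reagents that add atoms: water, O
Why: Mild acid-catalysed ketal hydrolysis, for which PPTS should be weak enough to leave the allylic propanoate un-ionised and the acetate unhydrolysed.

**Step 16**
Reactants: 20 8β-acetoxy-3β-propanoyloxy-12-noreudesm-4-en-11-one
Product: 22 8β-acetoxy-3β-propanoyloxy-12-noreudesma-4,11(13)-dien-11-yl trifluoromethanesulfonate, via potassium enolate 21 (not isolated)
Conditions: KN(SiMe3)2 (1.05 equiv), THF, −78 °C; then 5-chloro-2-pyridyl-NTf2, −78 °C; aq. NH4Cl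
Reagents that add atoms: N-(5-chloropyridin-2-yl)-1,1,1-trifluoro-N-(trifluoromethylsulfonyl)methanesulfonamide, O=S(=O)(N(c1ccc(Cl)cn1)S(=O)(=O)C(F)(F)F)C(F)(F)F
Why: Kinetic enolate formation and O-sulfonylation, in which the bulky amide base removes a methyl proton of the ketone (the most acidic carbonyl compound present) at −78 °C and the triflimide traps the terminal enolate before it can equilibrate towards C7, where loss of the β-acetate would threaten.

**Step 17**
Reactants: 22 8β-acetoxy-3β-propanoyloxy-12-noreudesma-4,11(13)-dien-11-yl trifluoromethanesulfonate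
Product: 23 methyl 8β-acetoxy-3β-propanoyloxyeudesma-4,11(13)-dien-12-oate, (3S,7R,8R,10R), CNP0198123.1
Conditions: Pd(OAc)2 (cat.), PPh3, CO (1 atm), MeOH, Et3N, DMF, 40 °C
Reagents that add atoms: carbon monoxide, [C-]#[O+]; methanol, CO
Why: Palladium-catalysed methoxycarbonylation of an enol triflate, in which oxidative addition to zerovalent palladium, CO insertion and methanolysis of the acyl-palladium species build the 2-substituted acrylate without touching a stereocentre.

**Compound list**
1 | 2,4-dimethylphenol | Cc1ccc(O)c(C)c1 | starting material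
2 | rac-6-acetoxy-4,6-dimethylcyclohexa-2,4-dien-1-one (racemic) | CC(=O)O[C@@]1(C)C=C(C)C=CC1=O | intermediate
3 | methyl vinyl ketone (but-3-en-2-one) | CC(=O)C=C | starting material
4 | rac-7-endo-acetyl-3-acetoxy-3,5-dimethylbicyclo[2.2.2]oct-5-en-2-one (acetyl syn to C5=C6, acetoxy anti; racemic) | CC(=O)[C@H]1C[C@H]2C(C)=C[C@@H]1C(=O)[C@@]2(C)OC(C)=O | intermediate
5 | ethylene glycol | OCCO | starting material
6 | rac-3-acetoxy-3,5-dimethyl-7-endo-(2-methyl-1,3-dioxolan-2-yl)bicyclo[2.2.2]oct-5-en-2-one (racemic) | CC1(OCCO1)[C@H]2C[C@H]3C(C)=C[C@@H]2C(=O)[C@@]3(C)OC(C)=O | intermediate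
7 | rac-3,5-dimethyl-7-endo-(2-methyl-1,3-dioxolan-2-yl)bicyclo[2.2.2]oct-5-en-2-one (3-methyl anti to C5=C6; racemic) | CC1(OCCO1)[C@H]2C[C@H]3C(C)=C[C@@H]2C(=O)[C@H]3C | intermediate
8 | rac-2-ethenyl-3,5-dimethyl-7-endo-(2-methyl-1,3-dioxolan-2-yl)bicyclo[2.2.2]oct-5-en-2-ol (vinyl syn to C5=C6; racemic) | C=C[C@]1(O)[C@@H](C)[C@H]2C[C@H](C3(C)OCCO3)[C@@H]1C=C2C | intermediate
9 | 2-ethenyl-3,5-dimethyl-7-endo-(2-methyl-1,3-dioxolan-2-yl)bicyclo[2.2.2]oct-5-en-2-ol, single enantiomer (vinyl syn to C5=C6, 3-methyl and OH anti) | C=C[C@]1(O)[C@@H](C)[C@H]2C[C@H](C3(C)OCCO3)[C@@H]1C=C2C | intermediate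
10 | potassium alkoxide of 9 (not isolated) | C=C[C@]1([O-])[C@@H](C)[C@H]2C[C@H](C3(C)OCCO3)[C@@H]1C=C2C.[K+] | intermediate
11 | potassium 11,11-ethylenedioxy-4βH,5βH-12-noreudesma-2,8-dien-3-olate (not isolated) | [O-]C1=CC[C@]2(C)C=C[C@@H](C3(C)OCCO3)C[C@@H]2[C@@H]1C.[K+] | intermediate
12 | 11,11-ethylenedioxy-4βH,5βH-12-noreudesm-8-en-3-one (cis-fused; C15 α; C7 substituent and C14 β) | O=C1CC[C@]2(C)C=C[C@@H](C3(C)OCCO3)C[C@@H]2[C@@H]1C | intermediate
13 | 11,11-ethylenedioxy-3-trimethylsilyloxy-5βH-12-noreudesma-3,8-diene | CC1=C(O[Si](C)(C)C)CC[C@]2(C)C=C[C@@H](C3(C)OCCO3)C[C@H]12 | intermediate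
14 | 11,11-ethylenedioxy-12-noreudesma-4,8-dien-3-one | O=C1CC[C@]2(C)C=C[C@@H](C3(C)OCCO3)CC2=C1C | intermediate
15 | 9α-bromo-11,11-ethylenedioxy-8β-hydroxy-12-noreudesm-4-en-3-one | O=C1CC[C@]2(C)[C@H](Br)[C@@H](O)[C@@H](C3(C)OCCO3)CC2=C1C | intermediate
16 | 11,11-ethylenedioxy-8β-hydroxy-12-noreudesm-4-en-3-one | O=C1CC[C@]2(C)C[C@@H](O)[C@@H](C3(C)OCCO3)CC2=C1C | intermediate
17 | 8β-acetoxy-11,11-ethylenedioxy-12-noreudesm-4-en-3-one | O=C1CC[C@]2(C)C[C@@H](OC(C)=O)[C@@H](C3(C)OCCO3)CC2=C1C | intermediate
18 | 8β-acetoxy-11,11-ethylenedioxy-12-noreudesm-4-en-3β-ol | O[C@H]1CC[C@]2(C)C[C@@H](OC(C)=O)[C@@H](C3(C)OCCO3)CC2=C1C | intermediate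
19 | 8β-acetoxy-11,11-ethylenedioxy-3β-propanoyloxy-12-noreudesm-4-ene | CCC(=O)O[C@H]1CC[C@]2(C)C[C@@H](OC(C)=O)[C@@H](C3(C)OCCO3)CC2=C1C | intermediate
20 | 8β-acetoxy-3β-propanoyloxy-12-noreudesm-4-en-11-one | CCC(=O)O[C@H]1CC[C@]2(C)C[C@@H](OC(C)=O)[C@@H](C(C)=O)CC2=C1C | intermediate
21 | potassium 8β-acetoxy-3β-propanoyloxy-12-noreudesma-4,11(13)-dien-11-olate (not isolated) | CCC(=O)O[C@H]1CC[C@]2(C)C[C@@H](OC(C)=O)[C@@H](C(=C)[O-])CC2=C1C.[K+] | intermediate
22 | 8β-acetoxy-3β-propanoyloxy-12-noreudesma-4,11(13)-dien-11-yl trifluoromethanesulfonate | CCC(=O)O[C@H]1CC[C@]2(C)C[C@@H](OC(C)=O)[C@@H](C(=C)OS(=O)(=O)C(F)(F)F)CC2=C1C | intermediate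
23 | methyl 8β-acetoxy-3β-propanoyloxyeudesma-4,11(13)-dien-12-oate, (3S,7R,8R,10R) | C=C(C(=O)OC)[C@H]1CC2=C(C)[C@@H](OC(=O)CC)CC[C@]2(C)C[C@H]1OC(C)=O | target

**Totals**
Total step count: 17. Longest linear sequence: 17 steps (1 → 23; 3, 5 and the reagents are bought).

**Steps most likely to fail**

Step 10 (bromohydrin). What may go wrong: opening of the bromonium ion at the wrong carbon or from the wrong face, because C8 is crowded by the neighbouring dioxolane, or capture of the bromonium ion by a ketal oxygen. The fallback sets out from 14 and comes back at 19; it reaches C8 by hydroboration and sets its configuration by ketone reduction. Luche reduction of 14 (NaBH4, CeCl3·7H2O, MeOH) should give 11,11-ethylenedioxy-12-noreudesma-4,8-dien-3β-ol F1. Acylation with (EtCO)2O/DMAP gives 11,11-ethylenedioxy-3β-propanoyloxy-12-noreudesma-4,8-diene F2. Hydroboration of the disubstituted C8=C9 bond with BH3·SMe2 at 0 °C (the tetrasubstituted C4=C5 bond reacts far more slowly) and oxidation with NaBO3·4H2O should place oxygen mainly at C8, away from quaternary C10, to give 11,11-ethylenedioxy-8α-hydroxy-3β-propanoyloxy-12-noreudesm-4-ene F3; a C9 regioisomer would be removed at the ketone stage. Oxidation with the triacetoxy periodinane (DMP, CH2Cl2) gives 11,11-ethylenedioxy-3β-propanoyloxy-12-noreudesm-4-en-8-one F4. LiBH(s-Bu)3 at −78 °C should attack from the equatorial α side, anti to the axial C14 methyl, to give the axial alcohol 11,11-ethylenedioxy-8β-hydroxy-3β-propanoyloxy-12-noreudesm-4-ene F5. Acetylation (Ac2O, DMAP) returns to 19.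

Step 16 (enol triflate). What may go wrong: equilibration of the enolate towards C7 with β-elimination of the C8 acetate, or transfer of the acetyl group from O8 to the enolate carbon. The fallback sets out from 20 and comes back at 22; it never lets a free enolate build up. LiN(i-Pr)2 is added to 20 in the presence of Me3SiCl (internal quench, THF, −78 °C), so that the kinetic enolate is trapped at once as 8β-acetoxy-3β-propanoyloxy-11-trimethylsilyloxy-12-noreudesma-4,11(13)-diene F6. CsF and PhNTf2 in DME at rt then convert the silyl enol ether into 22, the enolate being triflated as fast as fluoride releases it.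

Step 7 (anionic oxy-Cope). What may go wrong: fragmentation or isomerisation of the alkoxide faster than the [3,3] shift, which is slowed because bond formation at the methyl-bearing olefin carbon creates a quaternary centre. The fallback sets out from 9 and comes back at 12; it keeps the same disconnection but runs it as a neutral, thermal siloxy-Cope rearrangement. Silylation of 9 with N-trimethylsilylimidazole (60 °C) gives 2-ethenyl-3,5-dimethyl-7-endo-(2-methyl-1,3-dioxolan-2-yl)-2-trimethylsilyloxybicyclo[2.2.2]oct-5-ene F7. Heating in a sealed, base-washed tube (PhMe, about 250 °C) should give, through the same boat array, 11,11-ethylenedioxy-3-trimethylsilyloxy-4βH,5βH-12-noreudesma-2,8-diene F8. K2CO3 in MeOH cleaves the silyl enol ether to 12.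

**Further compounds**
F1 | step 10 | 11,11-ethylenedioxy-12-noreudesma-4,8-dien-3β-ol | O[C@H]1CC[C@]2(C)C=C[C@@H](C3(C)OCCO3)CC2=C1C
F2 | step 10 | 11,11-ethylenedioxy-3β-propanoyloxy-12-noreudesma-4,8-diene | CCC(=O)O[C@H]1CC[C@]2(C)C=C[C@@H](C3(C)OCCO3)CC2=C1C
F3 | step 10 | 11,11-ethylenedioxy-8α-hydroxy-3β-propanoyloxy-12-noreudesm-4-ene | CCC(=O)O[C@H]1CC[C@]2(C)C[C@H](O)[C@@H](C3(C)OCCO3)CC2=C1C
F4 | step 10 | 11,11-ethylenedioxy-3β-propanoyloxy-12-noreudesm-4-en-8-one | CCC(=O)O[C@H]1CC[C@]2(C)CC(=O)[C@@H](C3(C)OCCO3)CC2=C1C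
F5 | step 10 | 11,11-ethylenedioxy-8β-hydroxy-3β-propanoyloxy-12-noreudesm-4-ene | CCC(=O)O[C@H]1CC[C@]2(C)C[C@@H](O)[C@@H](C3(C)OCCO3)CC2=C1C
F6 | step 16 | 8β-acetoxy-3β-propanoyloxy-11-trimethylsilyloxy-12-noreudesma-4,11(13)-diene | CCC(=O)O[C@H]1CC[C@]2(C)C[C@@H](OC(C)=O)[C@@H](C(=C)O[Si](C)(C)C)CC2=C1C
F7 | step 7 | 2-ethenyl-3,5-dimethyl-7-endo-(2-methyl-1,3-dioxolan-2-yl)-2-trimethylsilyloxybicyclo[2.2.2]oct-5-ene | C=C[C@]1(O[Si](C)(C)C)[C@@H](C)[C@H]2C[C@H](C3(C)OCCO3)[C@@H]1C=C2C
F8 | step 7 | 11,11-ethylenedioxy-3-trimethylsilyloxy-4βH,5βH-12-noreudesma-2,8-diene | C[Si](C)(C)OC1=CC[C@]2(C)C=C[C@@H](C3(C)OCCO3)C[C@@H]2[C@@H]1C
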